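**Remark on the chemistry:** the terminal rings and their precursors (20–23) are enolised β-triketones and are drawn as one tautomer. The silyl enol ethers 14–16 are taken as mixtures of double-bond isomers; the geometry is lost in step 11.

## The problem

CNP0188003.0 (23) is a linear pentamer. Rings A and E are 2-butyryl-6,6-dimethylcyclohexane-1,3,5-trione units (enolised), rings B, C and D are butyrylphloroglucinols, and four CH2 bridges join them in the order A–B–C–D–E. There is no stereocentre, so nothing has to be controlled stereochemically; the task is sequence and regiochemistry. Every carbon of rings B, C and D is substituted, and each bridge must sit between two defined rings, which a statistical methylene-bridging condensation cannot guarantee. Free methylene-bridged acylphloroglucinols exchange their bridges in base (rottlerone-type change), electron-rich diarylmethanes can be cleaved by strong acid, and the polyphenol and triketone units chelate metals and oxidise in air. The phenols are therefore best carried as methyl ethers to the last step. The butyryl ketones are best introduced late, because they would not survive organolithium, dianion and amide-base chemistry. The quaternary C(CH3)2 carbon of rings A and E is classically made by C-methylation of a phloroglucinol, with O- versus C-alkylation and over-alkylation problems. The feature that opens a different route is the following: in rings A and E the C(CH3)2 carbon and one neighbouring carbonyl carbon form a Me2C–C=O unit with the constitution of dimethylketene. The other four ring carbons (the bridge-bearing carbon, the carbonyl next to it, the future butyryl-bearing CH and the third carbonyl) are C4, C3, C2 and C1 of a 3-oxo ester whose C4 carries the benzylic CH2 of ring B or D, that is, of its 1-methoxy-1,3-bis(silyloxy)diene.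

## Retrosynthesis

**Phenol release (23 from 22).** The nine aryl O–CH3 bonds are cut last. Methyl ethers are the only phenol protection that tolerates everything before this point: organolithiums, an ester dianion, acid/silane, amide base and Lewis acids. By then the five acyl groups deactivate the rings and make the bridges less prone to acid cleavage. The forward step asks only for exhaustive ether cleavage (BBr3).

**Butyryl groups (22 from 21 from 20).** Five C–C(=O) bonds are cut: three aryl–acyl bonds on rings B, C, D and two on the triones A and E. Carrying the ketones from the start would mirror the natural order but would block steps 3, 5, 6 and 9. Cutting them late leaves every earlier intermediate ketone-free. Forward, the triones are acylated first under neutral acyl-transfer conditions (21). They are then already blocked and chelated when the three arenes are acylated at their only free carbon under Friedel–Crafts conditions (22).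

**Terminal rings (20 from 16 and two molecules of 18).** In each of rings A and E two bonds are cut: the bond from the bridge-bearing ring carbon to the adjacent carbonyl carbon, and the bond from the C(CH3)2 carbon to the carbonyl carbon on its far side. This gives the bis[1-methoxy-1,3-bis(trimethylsilyloxy)diene] 16 and dimethylketene 18. Two neighbouring cuts were weighed. C-methylation of a preformed phloroglucinol ring has selectivity problems. A Dieckmann closure needs a longer, quaternary-carbon-containing arm. The ketene cut removes both rings and both quaternary carbons at once and leaves a precursor whose arms come from methyl acetoacetate. The forward reaction must form C–C bonds across the ketene C=C, not a four-membered ring or a bond through the ketene oxygen.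

**Dienes (16 from 14 from 13).** Four O–Si bonds are cut. The bis(β-keto ester) 13 is silylated in the usual two stages: enol silylation to 14, then γ-deprotonation (15) and silylation.

**Arms (13 from 12 from 9 and 10).** The bond between the benzylic carbon and the γ-carbon of methyl acetoacetate (10) is cut. Alkylating the dianion with a benzylic halide would need a 2,4,6-trimethoxybenzyl halide, which ionises spontaneously. The aldehyde 9 is the stable equivalent: dianion aldol gives 12, and the same electron-rich aryl group that rules out the halide makes ionic removal of the benzylic hydroxyl easy.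

**Aldehydes (9 from 7).** Two aryl–CHO bonds are cut, made by bromine–lithium exchange (8) and formylation. The bromines are already in place on rings B and D, so the nearly equal free positions of rings B, C and D never have to be told apart.

**Core (7 from 6 from 2 and 4).** The two inner bridges are cut at the aryl–CH2 bond on the B and D side. Ring C enters as the bis-electrophile 4 and rings B and D as the aryllithium 5, so ring C can only end up in the middle; the bis(carbinol) 6 is reduced to 7. A one-pot methylene-bridging condensation would be shorter but gives oligomer mixtures.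

**Building blocks.** Dibromide 2 comes from 1,3,5-trimethoxybenzene (1) by bromination. Dialdehyde 4 comes from 2,4,6-trimethoxybenzaldehyde (3) by a second formylation. Ketene 18 comes from 2-bromo-2-methylpropanoyl bromide (17) and zinc.

## Roads not taken

**Alternative 1:** The cut is at the two inner aryl–CH2 bonds. The ring C bis(benzylic pinacolboronate) A2 would be coupled twice with 2-bromo-1,3,5-trimethoxybenzene A3 under Pd(PPh3)4 (zerovalent palladium) and K3PO4 to give the nonamethoxy trimer A1.
- Merits: the conditions are neutral to basic, no benzylic cation is involved, and the sequence B–C–D is fixed by the coupling partners.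
- Weak points: A2 must be made from benzylic halides that ionise easily. Transmetalation of an sp3 boronate onto a di-ortho-methoxy aryl bromide is slow and protodeboronation competes. Above all, A1 has five electronically similar free positions (four on rings B and D, one on ring C), so the outer bridges cannot be placed selectively. The plan is also silent on rings A and E.
- Comparison: as a way to make the core it is milder than steps 3 and 4 here, which expose bromoarenes and diarylmethanes to acid. Against that, the chosen plan carries a bromine into each of rings B and D with aryllithium 5, so 7 is already differentiated, and it spends its key step on the hardest part of the molecule, not the easiest.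

**Alternative 2:** Rings B and D would be built de novo. The ring C bis(siloxyalkyne) A5 would be heated with two equivalents of cyclobutenone A6; each vinylketene–alkyne cascade closes one aromatic ring and gives the protected trimer A4.
- Merits: each new ring is formed regiospecifically with three differentiated oxygens (free OH, silyl ether, ethyl ether) and a benzylic methyl ether as a handle for the outer bridge. In this respect it is better than the chosen plan, where the nine oxygens are all alike.
- Weak points: rings B and D are phloroglucinol rings that can be bought as the trimethyl ether. A5 contains two sensitive ynol silyl ethers and A6 is itself a multistep compound. Two thermal cascades must both succeed. The mixed protecting groups need separate removal. Rings A and E and all five butyryl groups are still missing.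
- Comparison: the chosen plan obtains the same regiochemical information from one bromine per ring at far lower step cost.

**Alternative 3:** In each terminal ring the bond between the future butyryl-bearing carbon and the adjacent ring carbonyl is cut. NaOMe would convert the terminal acetyl group of the bis(dioxo ester) A8 into its enolate, which attacks the neighbouring methyl ester (double Dieckmann closure) to give the pentamer A7, which lacks only the two terminal butyryl groups.
- Merits: Dieckmann closure of 2,2-dialkyl-3,5-dioxo esters to gem-dialkyl cyclohexanetriones is established, and the quaternary carbon arrives ready-made. The ring closure itself is safer than the key step chosen here, and this must be admitted.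
- Weak points: in A8 the bridge-bearing carbon sits between two ketones and is deprotonated first, so the closing enolate is a dianion. The non-enolisable β-keto ester next to the quaternary carbon is prone to retro-Claisen cleavage by methoxide. A8 carries free phenols on methylene-bridged acylphloroglucinols, exactly the situation in which base scrambles bridges. Each arm needs a five-carbon quaternary building block attached to a benzylic carbon.
- Comparison: the chosen plan sets against the precedent of Alternative 3 a two-step arm from methyl acetoacetate, ring closure on a fully O-methylated core without strong base, and a fallback from 9 that uses only known chemistry.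

Key step: step 11

## Route

Step 1
Reactants: 1 1,3,5-trimethoxybenzene
Product: 2 2,4-dibromo-1,3,5-trimethoxybenzene
Conditions: NBS (2.05 equiv), MeCN, 0 °C → rt
Reagents that add atoms: N-bromosuccinimide, O=C1CCC(=O)N1Br
Why: Electrophilic aromatic bromination; each bromine slightly deactivates the ring, so two equivalents should stop at the 2,4-dibromide and leave the third position free.

Step 2
Reactants: 3 2,4,6-trimethoxybenzaldehyde
Product: 4 2,4,6-trimethoxybenzene-1,3-dicarbaldehyde
Conditions: Cl2CHOMe, TiCl4, CH2Cl2, −10 °C → rt; then aq. HCl
Reagents that add atoms: dichloromethyl methyl ether, COC(Cl)Cl; water, O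
Why: Rieche formylation; C3 is ortho to two methoxy groups, para to the third and meta to the formyl group, so the ring should still accept one more formyl group, and the temperature is kept low to avoid ether cleavage next to the aldehyde.

Step 3
Reactants: 2 2,4-dibromo-1,3,5-trimethoxybenzene; 4 2,4,6-trimethoxybenzene-1,3-dicarbaldehyde
Product: 6 (2,4,6-trimethoxy-1,3-phenylene)bis[(3-bromo-2,4,6-trimethoxyphenyl)methanol] as a meso/racemic mixture, via (3-bromo-2,4,6-trimethoxyphenyl)lithium 5 (not isolated)
Conditions: 2 (2.4 equiv), n-BuLi (2.4 equiv), THF, −78 °C; then 4, −78 → 0 °C; H2O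
Reagents that add atoms: none
Why: Mono bromine–lithium exchange followed by 1,2-addition of the aryllithium to both non-enolisable aldehyde groups; the second exchange on 2 is much slower than the first, so one bromine per ring is retained. The two carbinol centres form without control and are removed in step 4.

Step 4
Reactants: 6 bis(carbinol)
Product: 7 2,4-bis[(3-bromo-2,4,6-trimethoxyphenyl)methyl]-1,3,5-trimethoxybenzene (dibromo B–C–D trimer)
Conditions: Et3SiH (6 equiv), CF3CO2H (3 equiv), CH2Cl2, −40 → 0 °C
Reagents that add atoms: none
Why: Ionic hydrogenation of diarylcarbinols; the carbinols are flanked by six methoxy groups and ionise under little acid, and the silane in excess traps each diarylmethyl cation irreversibly as the CH2 bridge.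

Step 5
Reactants: 7 dibromo B–C–D trimer
Product: 9 3,3'-[(2,4,6-trimethoxy-1,3-phenylene)bis(methylene)]bis(2,4,6-trimethoxybenzaldehyde), via dilithiated trimer 8 (not isolated)
Conditions: n-BuLi (2.4 equiv), THF, −78 °C; DMF, −78 → 0 °C; aq. HCl
Reagents that add atoms: N,N-dimethylformamide, CN(C)C=O
Why: Bromine–lithium exchange on two separate rings followed by formylation with DMF (Bouveault type); exchange at −78 °C is far faster than deprotonation of the bridges or of the free arene positions.

Step 6
Reactants: 9 trimer dialdehyde; 10 methyl acetoacetate
Product: 12 dimethyl 5,5'-{(2,4,6-trimethoxy-1,3-phenylene)bis[methylene(2,4,6-trimethoxy-3,1-phenylene)]}bis(5-hydroxy-3-oxopentanoate) as a diastereomer mixture, via methyl acetoacetate dianion 11 (not isolated)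
Conditions: 10 (3 equiv), NaH, THF, 0 °C; n-BuLi, 0 °C; then 9, −78 °C; 1 M HCl, −78 → 0 °C
Reagents that add atoms: none
Why: Weiler dianion aldol; the γ-carbon of the dianion is the more nucleophilic site and adds to the hindered, non-enolisable aldehydes. The carbinol configuration is irrelevant because the hydroxyl is removed in step 7, and any dehydrated material converges there as well.

Step 7
Reactants: 12 bis(δ-hydroxy-β-keto ester)
Product: 13 dimethyl 5,5'-{(2,4,6-trimethoxy-1,3-phenylene)bis[methylene(2,4,6-trimethoxy-3,1-phenylene)]}bis(3-oxopentanoate)
Conditions: Et3SiH (10 equiv), CF3CO2H (5 equiv), CH2Cl2 (0.01 M), −20 → 0 °C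
Reagents that add atoms: none
Why: Ionic hydrogenation (Kursanov–Parnes type); the trimethoxyaryl carbinol ionises under weak acid and the benzylic cation, or the aryl enone formed from it by proton loss and re-protonated at oxygen, takes hydride from the silane at the benzylic carbon. The dialkyl ketone of the β-keto ester is not reduced under these conditions, and dilution with excess silane disfavours capture of the cation by free arene positions.

Step 8
Reactants: 13 bis(β-keto ester)
Product: 14 bis(silyl enol ether) in which each arm is ArCH2CH2C(OSiMe3)=CHCO2Me (mainly Z)
Conditions: Me3SiCl, Et3N, toluene, rt; filtration under argon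
Reagents that add atoms: chlorotrimethylsilane, C[Si](C)(C)Cl
Why: O-silylation of the β-keto ester enol, the standard first stage of 1,3-bis(silyloxy)diene synthesis.

Step 9
Reactants: 14 bis(silyl enol ether)
Product: 16 bis[1-methoxy-1,3-bis(trimethylsilyloxy)diene] in which each arm is ArCH2CH=C(OSiMe3)CH=C(OMe)OSiMe3, via dilithium bis(dienolate) 15 (not isolated)
Conditions: LiN(i-Pr)2 (2.6 equiv), THF, −78 °C; Me3SiCl, −78 °C → rt; used crude
Reagents that add atoms: chlorotrimethylsilane, C[Si](C)(C)Cl
Why: Kinetic γ-deprotonation of the 3-silyloxy enoate and O-silylation of the ester dienolate, the standard second stage for 4-substituted 1,3-bis(silyloxy)dienes; the arene and bridge C–H bonds are too weakly acidic to compete at −78 °C.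

Step 10
Reactants: 17 2-bromo-2-methylpropanoyl bromide
Product: 18 dimethylketene (ethyl acetate solution)
Conditions: Zn, EtOAc, gentle reflux under N2 at reduced pressure, codistillation; used at once, O2 excluded
Reagents that add atoms: none
Why: Zinc-mediated 1,2-dehalogenation of an α-bromoacyl bromide, the classical laboratory preparation of dimethylketene; keeping it in solution under inert gas avoids dimerisation and peroxide formation.

Step 11
Reactants: 16 bis[1-methoxy-1,3-bis(trimethylsilyloxy)diene]; 18 dimethylketene
Product: 20 nonamethoxy pentamer in which rings B and D each carry a (2,4-dihydroxy-3,3-dimethyl-6-oxocyclohexa-1,4-dien-1-yl)methyl group (unacylated rings A and E), via bis(silyl ketal) cycloadduct 19 (not isolated)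
Conditions: 16, Me3SiOTf (0.2 equiv), 2,6-di-tert-butyl-4-methylpyridine (0.3 equiv), CH2Cl2, −78 °C; 18 (6 equiv) added slowly, −78 → −20 °C; then 1 M HCl, THF, 0 °C → rt
Reagents that add atoms: none
Why: Proposed new method: a silyl-triflate-catalysed formal [4+2] annulation of a 1-methoxy-1,3-bis(silyloxy)diene with the C=C bond of a dialkylketene; the closest known reaction types are the Lewis-acid-mediated formal [4+2] and [3+3] cyclisations of 1,3-bis(silyloxy)dienes with acyl electrophiles, the [2+2] and formal [4+2] cycloadditions of ketenes with siloxydienes and ketene acetals, and Lewis-acid-promoted ketene–alkene cycloadditions. Me3SiOTf silylates the ketene oxygen, and the diene terminus C4 (the carbon bearing the benzylic CH2, the most nucleophilic site) attacks the central ketene carbon, giving a silyl enol ether Me2C=C(OSiMe3)– on C4 and a 1-methoxy-1,3-bis(silyloxy)allyl cation over C1–C3. The tetrasubstituted enol ether carbon then adds to C1 of that cation in a Mukaiyama-type cation–enol ether closure, which forms the bond from the dimethyl carbon to the former ketene acetal carbon, closes each of rings A and E as a six-membered carbocycle (19) and releases the silyl cation to carry the chain. Aqueous HCl hydrolyses the mixed silyl methyl ketal and the ring silyl enol ether to the enolised 2,2-dimethyl-1,3,5-trione; the two transient stereocentres per ring are erased, so no stereocontrol is needed. The selectivity required is C–C bond formation across the ketene C=C in preference to four-membered closure at C3 or closure through the ketene oxygen to a pyranone: silylation blocks that oxygen, a donor–acceptor 3-silyloxycyclobutanone can reopen to the same cation under the silyl Lewis acid, and only the six-membered closure is irreversible. Regiochemistry follows from polarity (diene C4 to the ketene carbonyl carbon); slow addition of 18 at low temperature keeps ketene oligomerisation and acylation of the free arene positions behind capture by the far more nucleophilic diene, and the hindered pyridine removes traces of triflic acid that would protodesilylate 16.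

Step 12
Reactants: 20 pentamer with unacylated rings A and E
Product: 21 nonamethoxy pentamer in which rings B and D each carry a (5-butanoyl-2,4-dihydroxy-3,3-dimethyl-6-oxocyclohexa-1,4-dien-1-yl)methyl group
Conditions: n-PrCO2H, DCC, DMAP, CH2Cl2, 0 °C → rt
Reagents that add atoms: butanoic acid, CCCC(=O)O
Why: O-acylation of the cyclic 1,3-dione enol followed by DMAP-mediated O-to-C acyl migration, as used for 2-acylcyclohexane-1,3-diones; the only ring carbon still bearing hydrogen gives the stable chelated triketone, and the methoxyarenes are inert under these neutral conditions.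

Step 13
Reactants: 21 pentamer with butyrylated rings A and E
Product: 22 pentabutyryl nonamethyl ether (the nona-O-methyl ether of the target, with a butanoyl group on the one free carbon of each of rings B, C and D)
Conditions: n-PrCOCl, TiCl4, CH2Cl2, −20 → 0 °C; then cold 1 M HCl
Reagents that add atoms: butanoyl chloride, CCCC(=O)Cl
Why: Friedel–Crafts acylation at the single free position of each trimethoxyarene, which is ortho to two methoxy groups and para to the third; the acyl triones are tied up as titanium chelates, and any enol ester formed on them is hydrolysed on work-up.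

Step 14
Reactants: 22 pentabutyryl nonamethyl ether
Product: 23 CNP0188003.0
Conditions: BBr3 (excess), CH2Cl2, −78 °C → rt; then H2O, 0 °C
Reagents that add atoms: none
Why: Lewis-acid cleavage of aryl methyl ethers; the six ethers ortho to the aryl ketones should go first with chelation assistance and the three ethers between the bridges with excess reagent, while the acyl groups deactivate the rings against acid-induced bridge cleavage. Boron chelates of the triketones are hydrolysed on work-up.

## Compound list

1 | 1,3,5-trimethoxybenzene | COc1cc(OC)cc(OC)c1 | starting material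
2 | 2,4-dibromo-1,3,5-trimethoxybenzene | COc1cc(OC)c(Br)c(OC)c1Br | intermediate
3 | 2,4,6-trimethoxybenzaldehyde | COc1cc(OC)c(C=O)c(OC)c1 | starting material
4 | 2,4,6-trimethoxybenzene-1,3-dicarbaldehyde | COc1cc(OC)c(C=O)c(OC)c1C=O | intermediate
5 | (3-bromo-2,4,6-trimethoxyphenyl)lithium (not isolated) | [Li]c1c(OC)cc(OC)c(Br)c1OC | intermediate
6 | (2,4,6-trimethoxy-1,3-phenylene)bis[(3-bromo-2,4,6-trimethoxyphenyl)methanol], meso/racemic mixture | COc1cc(OC)c(C(O)c2c(OC)cc(OC)c(Br)c2OC)c(OC)c1C(O)c1c(OC)cc(OC)c(Br)c1OC | intermediate
7 | 2,4-bis[(3-bromo-2,4,6-trimethoxyphenyl)methyl]-1,3,5-trimethoxybenzene | COc1cc(OC)c(Cc2c(OC)cc(OC)c(Br)c2OC)c(OC)c1Cc1c(OC)cc(OC)c(Br)c1OC | intermediate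
8 | dilithiated trimer, lithium in place of both bromines of 7 (not isolated) | COc1cc(OC)c(Cc2c(OC)cc(OC)c([Li])c2OC)c(OC)c1Cc1c(OC)cc(OC)c([Li])c1OC | intermediate
9 | 3,3'-[(2,4,6-trimethoxy-1,3-phenylene)bis(methylene)]bis(2,4,6-trimethoxybenzaldehyde) | COc1cc(OC)c(Cc2c(OC)cc(OC)c(C=O)c2OC)c(OC)c1Cc1c(OC)cc(OC)c(C=O)c1OC | intermediate
10 | methyl acetoacetate | COC(=O)CC(C)=O | starting material
11 | methyl acetoacetate dianion, sodium lithium salt (not isolated) | [Na+].[Li+].[CH2-]C(=O)[CH-]C(=O)OC | intermediate
12 | bis(δ-hydroxy-β-keto ester), each arm ArCH(OH)CH2C(=O)CH2CO2Me, diastereomer mixture | COc1cc(OC)c(Cc2c(OC)cc(OC)c(C(O)CC(=O)CC(=O)OC)c2OC)c(OC)c1Cc1c(OC)cc(OC)c(C(O)CC(=O)CC(=O)OC)c1OC | intermediate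
13 | bis(β-keto ester), each arm ArCH2CH2C(=O)CH2CO2Me | COc1cc(OC)c(Cc2c(OC)cc(OC)c(CCC(=O)CC(=O)OC)c2OC)c(OC)c1Cc1c(OC)cc(OC)c(CCC(=O)CC(=O)OC)c1OC | intermediate
14 | bis(silyl enol ether), each arm ArCH2CH2C(OSiMe3)=CHCO2Me, mixture of geometries | COc1cc(OC)c(Cc2c(OC)cc(OC)c(CCC(O[Si](C)(C)C)=CC(=O)OC)c2OC)c(OC)c1Cc1c(OC)cc(OC)c(CCC(O[Si](C)(C)C)=CC(=O)OC)c1OC | intermediate
15 | dilithium bis(dienolate), each arm ArCH2CH=C(OSiMe3)CH=C(OMe)OLi (not isolated) | [Li+].[Li+].COc1cc(OC)c(Cc2c(OC)cc(OC)c(CC=C(O[Si](C)(C)C)C=C([O-])OC)c2OC)c(OC)c1Cc1c(OC)cc(OC)c(CC=C(O[Si](C)(C)C)C=C([O-])OC)c1OC | intermediate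
16 | bis[1-methoxy-1,3-bis(trimethylsilyloxy)diene], each arm ArCH2CH=C(OSiMe3)CH=C(OMe)OSiMe3, mixture of geometries | COc1cc(OC)c(Cc2c(OC)cc(OC)c(CC=C(O[Si](C)(C)C)C=C(OC)O[Si](C)(C)C)c2OC)c(OC)c1Cc1c(OC)cc(OC)c(CC=C(O[Si](C)(C)C)C=C(OC)O[Si](C)(C)C)c1OC | intermediate
17 | 2-bromo-2-methylpropanoyl bromide | CC(C)(Br)C(=O)Br | starting material
18 | dimethylketene | CC(C)=C=O | intermediate
19 | bis(silyl ketal) cycloadduct, each new ring a 5-methoxy-6,6-dimethyl-3,5-bis(trimethylsilyloxy)cyclohex-3-en-1-one carrying the benzylic CH2 at C2, diastereomer mixture (not isolated) | COc1cc(OC)c(Cc2c(OC)cc(OC)c(CC3C(=O)C(C)(C)C(OC)(O[Si](C)(C)C)C=C3O[Si](C)(C)C)c2OC)c(OC)c1Cc1c(OC)cc(OC)c(CC2C(=O)C(C)(C)C(OC)(O[Si](C)(C)C)C=C2O[Si](C)(C)C)c1OC | intermediate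
20 | nonamethoxy pentamer with unacylated terminal trione rings | COc1cc(OC)c(Cc2c(OC)cc(OC)c(CC3=C(O)C(C)(C)C(O)=CC3=O)c2OC)c(OC)c1Cc1c(OC)cc(OC)c(CC2=C(O)C(C)(C)C(O)=CC2=O)c1OC | intermediate
21 | nonamethoxy pentamer with butyrylated rings A and E | COc1cc(OC)c(Cc2c(OC)cc(OC)c(CC3=C(O)C(C)(C)C(O)=C(C(=O)CCC)C3=O)c2OC)c(OC)c1Cc1c(OC)cc(OC)c(CC2=C(O)C(C)(C)C(O)=C(C(=O)CCC)C2=O)c1OC | intermediate
22 | pentabutyryl nonamethyl ether | CCCC(=O)c1c(OC)c(Cc2c(OC)c(C(=O)CCC)c(OC)c(CC3=C(O)C(C)(C)C(O)=C(C(=O)CCC)C3=O)c2OC)c(OC)c(Cc2c(OC)c(C(=O)CCC)c(OC)c(CC3=C(O)C(C)(C)C(O)=C(C(=O)CCC)C3=O)c2OC)c1OC | intermediate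
23 | CNP0188003.0 | CCCC(=O)C1=C(O)C(C)(C)C(O)=C(Cc2c(O)c(Cc3c(O)c(Cc4c(O)c(CC5=C(O)C(C)(C)C(O)=C(C(=O)CCC)C5=O)c(O)c(C(=O)CCC)c4O)c(O)c(C(=O)CCC)c3O)c(O)c(C(=O)CCC)c2O)C1=O | target

## Step count and least certain steps

Total: 14 steps. Longest linear sequence: 12 steps (1, 3, 4, 5, 6, 7, 8, 9, 11, 12, 13, 14); steps 2 and 10 are side branches.

**Step 11 (key step, proposed new method).** Ring closure may go through the ketene-derived oxygen, or the intermediate may lose silicon or pick up a proton before the second C–C bond forms; either ends in lactonisation to a pyranone on work-up. The ketene may also oligomerise under the silyl Lewis acid, or the diene may be protodesilylated. Fallback by known chemistry: the arm-building steps 6–11 are set aside. Dialdehyde 9 would be condensed with excess filicinic acid F1 (2,2-dimethylcyclohexane-1,3,5-trione, from phloroglucinol by double C-methylation with NaOMe/MeI) in the proline-catalysed three-component reductive alkylation with Hantzsch ester. The bis(arylidene) Knoevenagel adduct F2 would be reduced in the flask by hydride transfer, and the route is rejoined at 20.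

**Step 13.** The acylium ion may attack a bridge-bearing carbon and expel a trimethoxybenzyl cation (bridge cleavage and transbenzylation). Acylation at the crowded positions may stall, or ethers next to the new ketones may be cleaved unevenly. Fallback: the order is reversed. Compound 21 would be demethylated first (BBr3) to the nonaphenol F3. Its three free phloroglucinol nuclei, now far more nucleophilic, would then be C-acylated with butanoic acid in BF3·OEt2, which reaches 23 directly and bypasses 22.

**Step 14.** Cleavage of the three doubly flanked ethers may be incomplete. Long exposure to excess Lewis acid may cut bridges or cause dehydrative cyclisation between a freed phenol and the neighbouring trione enol. Fallback: a staged deprotection from 22. BCl3 at low temperature would remove only the six chelated ethers ortho to the aryl ketones and give the tri-O-methyl ether F4. Its three remaining ethers would be cleaved by the hard acid/soft nucleophile pair AlCl3/EtSH at 0 °C, returning to 23.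

**Step 7.** The benzylic cation may be captured by a free arene position of another molecule (oligomerisation), or the ester oxygen may close onto it (lactonisation), before hydride transfer. Fallback: 12 would be dehydrated (MsCl, Et3N, then DBU) to the bis(E-enone) F5. The enone C=C would be hydrogenated over Pd/C in EtOAc, rejoining at 13.

**Step 4.** Acid may cause bromine migration or protodebromination on the highly activated bromoarenes, and the diarylmethyl cation may be trapped by an arene position instead of the silane. Fallback: steps 3 and 4 are replaced. Dialdehyde 4 would be reduced with NaBH4 to the diol F6. F6 would then alkylate a large excess of 2-bromo-1,3,5-trimethoxybenzene (the bromide labelled A3 above) under Sc(OTf)3 catalysis in a Friedel–Crafts benzylation, rejoining at 7.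

## Further compounds

F1 | step 11 | filicinic acid (2,2-dimethylcyclohexane-1,3,5-trione, enol form) | CC1(C)C(O)=CC(=O)C=C1O
F2 | step 11 | bis(arylidene) Knoevenagel adduct of 9 and F1, mixture of alkene geometries | COc1cc(OC)c(Cc2c(OC)cc(OC)c(C=C3C(=O)CC(=O)C(C)(C)C3=O)c2OC)c(OC)c1Cc1c(OC)cc(OC)c(C=C2C(=O)CC(=O)C(C)(C)C2=O)c1OC
F3 | step 13 | nonaphenol pentamer with butyrylated rings A and E | Oc1cc(O)c(Cc2c(O)cc(O)c(CC3=C(O)C(C)(C)C(O)=C(C(=O)CCC)C3=O)c2O)c(O)c1Cc1c(O)cc(O)c(CC2=C(O)C(C)(C)C(O)=C(C(=O)CCC)C2=O)c1O
F4 | step 14 | pentabutyryl tri-O-methyl ether (one methoxy group left on each of rings B, C and D, between the two bridges) | CCCC(=O)c1c(O)c(Cc2c(O)c(C(=O)CCC)c(O)c(CC3=C(O)C(C)(C)C(O)=C(C(=O)CCC)C3=O)c2OC)c(OC)c(Cc2c(O)c(C(=O)CCC)c(O)c(CC3=C(O)C(C)(C)C(O)=C(C(=O)CCC)C3=O)c2OC)c1O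
F5 | step 7 | bis(E-enone), each arm ArCH=CHC(=O)CH2CO2Me | COc1cc(OC)c(Cc2c(OC)cc(OC)c(/C=C/C(=O)CC(=O)OC)c2OC)c(OC)c1Cc1c(OC)cc(OC)c(/C=C/C(=O)CC(=O)OC)c1OC
F6 | step 4 | (2,4,6-trimethoxy-1,3-phenylene)dimethanol | COc1cc(OC)c(CO)c(OC)c1CO
A1 | alternative 1 | nonamethoxy B–C–D trimer | COc1cc(OC)c(Cc2c(OC)cc(OC)cc2OC)c(OC)c1Cc1c(OC)cc(OC)cc1OC
A2 | alternative 1 | ring C bis(benzylic pinacolboronate) | COc1cc(OC)c(CB2OC(C)(C)C(C)(C)O2)c(OC)c1CB1OC(C)(C)C(C)(C)O1
A3 | alternative 1 | 2-bromo-1,3,5-trimethoxybenzene | COc1cc(OC)c(Br)c(OC)c1
A4 | alternative 2 | protected B–C–D trimer with methoxymethyl handles on rings B and D | COc1cc(OC)c(Cc2c(O)cc(OCC)c(COC)c2O[Si](C(C)C)(C(C)C)C(C)C)c(OC)c1Cc1c(O)cc(OCC)c(COC)c1O[Si](C(C)C)(C(C)C)C(C)C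
A5 | alternative 2 | ring C bis(siloxyalkyne) | COc1cc(OC)c(CC#CO[Si](C(C)C)(C(C)C)C(C)C)c(OC)c1CC#CO[Si](C(C)C)(C(C)C)C(C)C
A6 | alternative 2 | 3-ethoxy-2-(methoxymethyl)cyclobut-2-en-1-one | CCOC1=C(COC)C(=O)C1
A7 | alternative 3 | pentamer lacking the two terminal butyryl groups | O=C1C=C(O)C(C)(C)C(O)=C1Cc1c(O)c(Cc2c(O)c(Cc3c(O)c(CC4=C(O)C(C)(C)C(O)=CC4=O)c(O)c(C(=O)CCC)c3O)c(O)c(C(=O)CCC)c2O)c(O)c(C(=O)CCC)c1O
A8 | alternative 3 | bis(dioxo ester), each arm ArCH2CH(COCH3)C(=O)C(CH3)2CO2Me | COC(=O)C(C)(C)C(=O)C(C(C)=O)Cc1c(O)c(Cc2c(O)c(Cc3c(O)c(CC(C(C)=O)C(=O)C(C)(C)C(=O)OC)c(O)c(C(=O)CCC)c3O)c(O)c(C(=O)CCC)c2O)c(O)c(C(=O)CCC)c1O
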